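## Structural features

The target is a biflavonol with no stereocentre. Two 3-hydroxy-2-arylchromen-4-one units are joined by one diaryl ether oxygen that sits para to the chromone on each B ring (C4'–O–C4'). One half has a 5,7-dihydroxy ring A and a 3'-methoxy group next to the ether oxygen. The other half has a 5-hydroxy-7-methoxy ring A and a free 3'-hydroxyl next to the ether oxygen. The two halves differ only in O-methylation, so each must be built separately on an unsymmetrical, doubly ortho-oxygenated diaryl ether whose two one-carbon handles are kept apart. The 3-hydroxychromone units are the fragile part: hot alkali opens them and strong oxidants degrade them, and the free polyphenol is air-sensitive, so all phenols should be freed in one final hydrogenolysis. The real difficulty is building ring C with its C3 oxygen twice on A rings oxygenated at C5, where the one-pot alkaline peroxide cyclisation of a 2'-hydroxychalcone tends to close to the aurone. The key step uses the fact that C3 and C4 of ring C in the 5,7-dihydroxy half are adjacent, oxygen-bearing carbons. C4 can be a formyl group on ring A and C3 the carbonyl of an α-aryloxy arylacetaldehyde whose α-carbon is C2, so the two aldehyde carbons can be joined reductively. The resulting 3,4-diol needs only two alcohol oxidations to become the flavonol, and the stereocentres created in passing (C2, C3, C4) all vanish.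

## Logic of the disconnections

**25 to 24.** The four benzyl–oxygen bonds are cut. One hydrogenolysis then frees every masked phenol and the enol at once. The forward step must leave both chromone C2=C3 bonds and the diaryl ether untouched.

**24 to 23, 22 and 21.** In ring C of the 7-methoxy half, the C2=C3 unsaturation is taken back to the 2,3-dihydro level (23), and the O1–C2 bond is then cut to reveal an epoxy ketone (22, from its bis-acetal 21). Closing the ring with acid by attack of the phenol on the benzylic epoxide carbon avoids the five-membered closure that base favours for chalcones with a 6'-oxygen. The forward step needs 6-endo opening at the benzylic carbon and survival of the first flavonol.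

**21 to 20, and 20 to 17 and 19.** The epoxide oxygen is removed and the Cα=Cβ bond is cut as an aldol condensation. This reduces the second half to an aryl aldehyde (17) and a symmetrical acetophenone (19, one protection step from 18). Both phenols of 19 are masked, so epoxidation and ring closure are separate events. The condensation must be mild enough for the benzylated chromone in 17.

**17 to 15 (via 16).** The 3-O-benzyl bond and the aldehyde are retraced to the free enol and the dioxolane. The dioxolane hides the aldehyde through the hydride reduction and the electron-transfer step, and the benzyl ether shields the enol during the later base and peroxide steps.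

**15 to 13 (via 14).** The two carbonyl-level carbons C3 and C4 are taken back to carbinols. The forward step is a double alcohol oxidation without C3–C4 cleavage, followed by tautomerisation of the 3,4-dione.

**13 to 12 (key).** The C3–C4 bond is cut to two aldehydes. Ring C is thus formed at carbon, and ring A enters as a simple salicylaldehyde ether. The forward step must reduce the aromatic aldehyde first, close the ring faster than any loss of the aryloxy group, and stay intramolecular.

**12 to 11 to 10.** These are oxidation-state changes only: the dialdehyde comes from a diol, and the diol from an ester-aldehyde. The dialdehyde is enolisable at C2 and is therefore made last, under buffered conditions, and used at once.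

**10 to 7 and 9.** The O1–C2 bond is cut as a phenol alkylation by an α-bromo arylacetate. 9 comes from 8 by ortho-formylation, which fixes the regiochemistry that a statistical benzylation of a trihydroxybenzaldehyde would leave open. 7 comes from 5 through 6 by ionic bromination, because radical bromination would attack the dioxolane C–H and the benzylic ether positions.

**5 to 4, and 4 to 2 and 3.** The acetal is retraced to the aldehyde and the diaryl ether C–O bond is cut as a fluoride displacement activated by that aldehyde. 2 comes from 1 by benzylation. The forward step must displace fluoride without condensing the arylacetate methylene with the aldehyde.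

## Other disconnections considered

**Alternative 1:** The cut removes the C2–C3 bond and the C3–O bond of ring C in the 5,7-dihydroxy half and leaves O1–C2 for a later dehydration. In the forward step Rh2(OAc)4 would turn the aryl diazomethyl ketone A1 into a rhodium carbene. Benzyl alcohol A2 would add to give an oxonium ylide, and the diaryl ether aldehyde A3 would trap it in an aldol-type step before the proton shift, giving the α-benzyloxy-β-hydroxy ketone A4 as a diastereomer mixture. Oxidation of the carbinol, removal of the acetal on the ortho oxygen and cyclodehydration would then close ring C.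

- In its favour: it is convergent, the C3 oxygen arrives already benzylated, the B-ring partner is an ordinary aldehyde, and there is no hydride/oxidation detour and no fragile dialdehyde. On these points it is the equal or the better of the chosen plan.
- Against it here: the ylide must be intercepted by an electron-rich para-aryloxybenzaldehyde, a weak electrophile, in competition with plain O–H insertion. A1 is a hindered, electron-rich diazoketone whose preparation and handling carry a hazard. The ester on the other ring would then need an ω-oxygenated acetophenone partner that is not a catalogue compound.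
- Comparison: both plans have one chemoselectivity race at the key step (ylide trapping against proton shift there, ketyl cyclisation against aryloxide loss here). Step counts are similar. The chosen plan uses only catalogue reagents.

**Alternative 2:** The cut removes the C2'–C3' and C4'–C5' bonds of the catechol-type B ring of the 7-methoxy half, so that this benzene ring is assembled around the existing aryl–oxygen bond. In the forward step methyl coumalate A5 and the aryloxyethynyl boronate A6 would undergo a [4+2] cycloaddition followed by decarboxylative aromatisation to the boryl benzoate A7. Oxidation of the C–B bond would give the 3'-phenol.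

- In its favour: the positions of ester, boron and ether oxygen follow from the polarisation of the two partners, no activated fluoride or hot base is needed, and the two one-carbon handles arrive differentiated as ester and acetal. On the last point it is the equal of compound 5, and on the mildness of the ether construction it is the better.
- Against it here: A6 is a labile ynol ether boronate that itself needs several steps. The regiochemistry of pyrone–alkynylboronate cycloadditions is substituent-dependent and the reaction needs strong heating. The step solves the diaryl ether, which one fluoride displacement already provides, and leaves both C rings still to be built.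
- Comparison: it is more elegant in structure but clearly longer, and it does not address the hard part of the target.

**Alternative 3:** The cut removes C4–C4a and O1–C2 of ring C in the 5,7-dihydroxy half, so that ring A enters as unprotected phloroglucinol A8. In the forward step A8 and the α-benzyloxy β-keto ester A9 would be heated near 250 °C in a high-boiling aromatic ether. C-acylation of the phenol and cyclodehydration would give the 3-benzyloxy-5,7-dihydroxyflavone A10.

- In its favour: ring A needs no protecting group and no formyl group, the symmetry of A8 removes any regiochemical question on ring A, and one step delivers the whole protected flavonol. In step economy for this half it is better than the chosen plan.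
- Against it here: an α-benzyloxy β-keto ester at that temperature is open to retro-Claisen cleavage and benzyl loss. The Pechmann-type closure to a 4-arylcoumarin competes with chromone formation. The methyl ester on the other ring is a second acylating site. The free 5,7-diol of A10 would have to be reprotected or carried through the base and peroxide steps of the second half.
- Comparison: it is shorter but depends on one harsh step with several competing pathways. The chosen plan is longer, but each step is mild and has one defined main risk.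

Key step: step 9

Remark: the sp3 stereocentres that appear in 7, 10 to 14 and 21 to 23 are formed without control (racemic compounds or diastereomer mixtures), and all are destroyed before the achiral target 25.

## Steps

Step 1
Reactants: 1 4-fluoro-3-hydroxybenzaldehyde
Product: 2 3-(benzyloxy)-4-fluorobenzaldehyde
Conditions: BnBr, K2CO3, DMF, rt
Reagents that add atoms: benzyl bromide, BrCc1ccccc1
Why: Williamson ether synthesis on the phenoxide; the aryl fluoride does not react with carbonate at room temperature.

Step 2
Reactants: 2 3-(benzyloxy)-4-fluorobenzaldehyde; 3 methyl (4-hydroxy-3-methoxyphenyl)acetate (methyl homovanillate)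
Product: 4 methyl {4-[2-(benzyloxy)-4-formylphenoxy]-3-methoxyphenyl}acetate
Conditions: K2CO3, dry DMSO, 90 °C
Reagents that add atoms: none
Why: Nucleophilic aromatic substitution of the fluoride para to the formyl group by the phenoxide of 3; the weak carbonate base should deprotonate the phenol and not, to a useful extent, the arylacetate methylene.

Step 3
Reactants: 4 methyl {4-[2-(benzyloxy)-4-formylphenoxy]-3-methoxyphenyl}acetate
Product: 5 methyl {4-[2-(benzyloxy)-4-(1,3-dioxolan-2-yl)phenoxy]-3-methoxyphenyl}acetate
Conditions: (Me3SiOCH2)2, Me3SiOTf (cat.), CH2Cl2, −78 to −20 °C; pyridine quench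
Reagents that add atoms: 1,2-bis(trimethylsilyloxy)ethane, C[Si](C)(C)OCCO[Si](C)(C)C
Why: Noyori acetalisation; the aprotic low-temperature conditions should avoid the transesterification of the methyl ester that hot ethylene glycol and acid would cause.

Step 4
Reactants: 5 methyl {4-[2-(benzyloxy)-4-(1,3-dioxolan-2-yl)phenoxy]-3-methoxyphenyl}acetate
Product: 7 methyl bromo{4-[2-(benzyloxy)-4-(1,3-dioxolan-2-yl)phenoxy]-3-methoxyphenyl}acetate (racemic), via silyl ketene acetal 6 (not isolated)
Conditions: LiN(SiMe3)2, Me3SiCl, THF, −78 °C; then NBS, −78 to 0 °C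
Reagents that add atoms: N-bromosuccinimide, O=C1CCC(=O)N1Br; chlorotrimethylsilane, C[Si](C)(C)Cl (silyl group of 6 only)
Why: Ionic α-bromination of an ester through its silyl ketene acetal; this avoids radical conditions, under which the dioxolane C–H and the benzylic ether C–H bonds would be brominated, and trapping the enolate as 6 prevents alkylation of the enolate by the product.

Step 5
Reactants: 8 3,5-bis(benzyloxy)phenol
Product: 9 2,4-bis(benzyloxy)-6-hydroxybenzaldehyde
Conditions: MgCl2, Et3N, (CH2O)n, MeCN, reflux; aq HCl work-up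
Reagents that add atoms: paraformaldehyde (formaldehyde), C=O
Why: Magnesium-mediated ortho-formylation of a phenol (Casnati–Skattebøl); the magnesium phenoxide delivers formaldehyde only ortho to the hydroxyl, the two ortho positions are equivalent, and a second formaldehyde oxidises the benzylic alkoxide.

Step 6
Reactants: 7 methyl bromo{4-[2-(benzyloxy)-4-(1,3-dioxolan-2-yl)phenoxy]-3-methoxyphenyl}acetate; 9 2,4-bis(benzyloxy)-6-hydroxybenzaldehyde
Product: 10 methyl 2-[3,5-bis(benzyloxy)-2-formylphenoxy]-2-{4-[2-(benzyloxy)-4-(1,3-dioxolan-2-yl)phenoxy]-3-methoxyphenyl}acetate (racemic)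
Conditions: K2CO3, DMF, rt
Reagents that add atoms: none
Why: SN2 alkylation of the salicylaldehyde phenoxide by the activated benzylic α-bromo ester, forming the O1–C2 bond; room temperature and the electron-rich, hindered formyl group should hold back the intramolecular aldol closure to a dihydrobenzofuran.

Step 7
Reactants: 10 methyl 2-[3,5-bis(benzyloxy)-2-formylphenoxy]-2-{4-[2-(benzyloxy)-4-(1,3-dioxolan-2-yl)phenoxy]-3-methoxyphenyl}acetate
Product: 11 2-[3,5-bis(benzyloxy)-2-(hydroxymethyl)phenoxy]-2-{4-[2-(benzyloxy)-4-(1,3-dioxolan-2-yl)phenoxy]-3-methoxyphenyl}ethanol (racemic)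
Conditions: LiAlH4, THF, 0 °C; aq NaOH work-up
Reagents that add atoms: none
Why: Hydride reduction of ester and aldehyde to the diol; the acetal and ethers are inert, and the basic work-up protects the acid-labile trialkoxybenzyl alcohol.

Step 8
Reactants: 11 2-[3,5-bis(benzyloxy)-2-(hydroxymethyl)phenoxy]-2-{4-[2-(benzyloxy)-4-(1,3-dioxolan-2-yl)phenoxy]-3-methoxyphenyl}ethanol
Product: 12 2-[3,5-bis(benzyloxy)-2-formylphenoxy]-2-{4-[2-(benzyloxy)-4-(1,3-dioxolan-2-yl)phenoxy]-3-methoxyphenyl}acetaldehyde (racemic)
Conditions: Dess–Martin periodinane, NaHCO3, CH2Cl2, 0 °C to rt; aq Na2S2O3/NaHCO3; used at once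
Reagents that add atoms: none
Why: Double Dess–Martin oxidation under buffered, base-free conditions; the enolisable α-aryl-α-aryloxy aldehyde should survive if it meets neither amine base nor acid and goes directly into step 9.

Step 9
Reactants: 12 2-[3,5-bis(benzyloxy)-2-formylphenoxy]-2-{4-[2-(benzyloxy)-4-(1,3-dioxolan-2-yl)phenoxy]-3-methoxyphenyl}acetaldehyde
Product: 13 5,7-bis(benzyloxy)-2-{4-[2-(benzyloxy)-4-(1,3-dioxolan-2-yl)phenoxy]-3-methoxyphenyl}chromane-3,4-diol (mixture of stereoisomers)
Conditions: SmI2 (0.1 M in THF, 2.4 equiv, slow addition), t-BuOH (3 equiv), THF (0.01 M in 12), −78 to −40 °C; sat. aq NaHCO3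
Reagents that add atoms: none
Why: SmI2 should transfer one electron to the samarium-bound aromatic aldehyde to give a benzylic ketyl radical, which adds to the carbonyl carbon of the neighbouring aliphatic aldehyde held on the same trivalent samarium centre, and a second electron and protonation by t-BuOH then give the diol. The closest known reaction type is the SmI2-mediated intramolecular pinacol coupling of dialdehydes to cyclic 1,2-diols. Ring C closes at C3–C4 in the 6-exo-trig mode. The two new carbinol centres C3 and C4 are expected to be cis because both oxygens are bound to samarium in the closing transition state, while their relation to the C2 aryl group is left open, which is acceptable because step 10 erases C2, C3 and C4. The selectivity needed is reduction of the aromatic aldehyde before the α-aryloxy aldehyde, whose ketyl could expel the phenoxide of 9. The conjugated aldehyde should accept the electron more readily, and slow addition of HMPA-free SmI2 at −78 °C keeps the reductant scarce so that cyclisation outruns a second electron transfer. High dilution suppresses intermolecular coupling. Benzyl ethers, the dioxolane and the diaryl ether do not react with SmI2 under these conditions, and the bicarbonate quench protects the acid-labile C4 carbinol.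

Step 10
Reactants: 13 5,7-bis(benzyloxy)-2-{4-[2-(benzyloxy)-4-(1,3-dioxolan-2-yl)phenoxy]-3-methoxyphenyl}chromane-3,4-diol
Product: 15 5,7-bis(benzyloxy)-2-{4-[2-(benzyloxy)-4-(1,3-dioxolan-2-yl)phenoxy]-3-methoxyphenyl}-3-hydroxy-4H-chromen-4-one, via chromane-3,4-dione 14 (not isolated)
Conditions: IBX (4 equiv), DMSO, rt to 45 °C
Reagents that add atoms: none
Why: IBX in DMSO oxidises 1,2-diols to 1,2-diketones without C–C cleavage; the 2-aryl-3,4-dione 14 should enolise through C2–H to the conjugated 3-hydroxychromone, which removes all three stereocentres.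

Step 11
Reactants: 15 5,7-bis(benzyloxy)-2-{4-[2-(benzyloxy)-4-(1,3-dioxolan-2-yl)phenoxy]-3-methoxyphenyl}-3-hydroxy-4H-chromen-4-one
Product: 17 3-(benzyloxy)-4-{2-methoxy-4-[3,5,7-tris(benzyloxy)-4-oxo-4H-chromen-2-yl]phenoxy}benzaldehyde, via benzylated dioxolane 16 (not isolated)
Conditions: BnBr, K2CO3, DMF, rt; then 2 M aq HCl, THF, rt
Reagents that add atoms: benzyl bromide, BrCc1ccccc1; water, O
Why: O-Alkylation of the acidic flavonol enol followed in the same flask by acid hydrolysis of the aryl dioxolane; the benzyl ether protects the 3-hydroxychromone from the base and peroxide of steps 13 and 14.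

Step 12
Reactants: 18 1-(2,6-dihydroxy-4-methoxyphenyl)ethanone
Product: 19 1-[4-methoxy-2,6-bis(methoxymethoxy)phenyl]ethanone
Conditions: NaH, MeOCH2Cl, DMF, 0 °C to rt
Reagents that add atoms: chloromethyl methyl ether, COCCl
Why: Double acetal protection of both hydrogen-bonded phenols; with no free 2'-hydroxyl the later epoxide cannot cyclise under base, and the symmetry means either phenol can close the ring later.

Step 13
Reactants: 17 3-(benzyloxy)-4-{2-methoxy-4-[3,5,7-tris(benzyloxy)-4-oxo-4H-chromen-2-yl]phenoxy}benzaldehyde; 19 1-[4-methoxy-2,6-bis(methoxymethoxy)phenyl]ethanone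
Product: 20 (E)-3-(3-(benzyloxy)-4-{2-methoxy-4-[3,5,7-tris(benzyloxy)-4-oxo-4H-chromen-2-yl]phenoxy}phenyl)-1-[4-methoxy-2,6-bis(methoxymethoxy)phenyl]prop-2-en-1-one
Conditions: KOH, EtOH/THF, rt, under Ar
Reagents that add atoms: none
Why: Claisen–Schmidt condensation of the methyl ketone enolate with the non-enolisable aldehyde; dehydration gives the E-enone, and the fully O-protected 2,3-disubstituted chromone should tolerate hydroxide at room temperature.

Step 14
Reactants: 20 (E)-3-(3-(benzyloxy)-4-{2-methoxy-4-[3,5,7-tris(benzyloxy)-4-oxo-4H-chromen-2-yl]phenoxy}phenyl)-1-[4-methoxy-2,6-bis(methoxymethoxy)phenyl]prop-2-en-1-one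
Product: 21 trans-[3-(3-(benzyloxy)-4-{2-methoxy-4-[3,5,7-tris(benzyloxy)-4-oxo-4H-chromen-2-yl]phenoxy}phenyl)oxiran-2-yl][4-methoxy-2,6-bis(methoxymethoxy)phenyl]methanone (racemic)
Conditions: H2O2 (30% aq), NaOH (2 M aq), MeOH/THF, 0 °C to rt
Reagents that add atoms: hydrogen peroxide, OO
Why: Weitz–Scheffer nucleophilic epoxidation of the chalcone enone; the trans epoxide follows from the E-alkene by conjugate addition and ring closure, and the tetrasubstituted 2-aryl-3-alkoxychromone double bond is not attacked by hydroperoxide.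

Step 15
Reactants: 21 trans-[3-(3-(benzyloxy)-4-{2-methoxy-4-[3,5,7-tris(benzyloxy)-4-oxo-4H-chromen-2-yl]phenoxy}phenyl)oxiran-2-yl][4-methoxy-2,6-bis(methoxymethoxy)phenyl]methanone
Product: 23 trans-2-(3-(benzyloxy)-4-{2-methoxy-4-[3,5,7-tris(benzyloxy)-4-oxo-4H-chromen-2-yl]phenoxy}phenyl)-3,5-dihydroxy-7-methoxychroman-4-one (racemic), via dihydroxy chalcone epoxide 22 (not isolated)
Conditions: HCl (1.25 M in MeOH), MeOH/THF, 55 °C
Reagents that add atoms: none
Why: Acid removes both methoxymethyl groups, and a liberated phenol opens the protonated epoxide at the benzylic carbon (6-endo, favoured by the para-aryloxy-stabilised cation) to give the 2,3-trans dihydroflavonol; this acid-mediated closure is the standard way around aurone formation from 6'-oxygenated chalcones.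

Step 16
Reactants: 23 trans-2-(3-(benzyloxy)-4-{2-methoxy-4-[3,5,7-tris(benzyloxy)-4-oxo-4H-chromen-2-yl]phenoxy}phenyl)-3,5-dihydroxy-7-methoxychroman-4-one
Product: 24 2-(3-(benzyloxy)-4-{2-methoxy-4-[3,5,7-tris(benzyloxy)-4-oxo-4H-chromen-2-yl]phenoxy}phenyl)-3,5-dihydroxy-7-methoxy-4H-chromen-4-one
Conditions: I2, KOAc, AcOH, 90 °C
Reagents that add atoms: none
Why: Iodine–acetate dehydrogenation of a dihydroflavonol to the flavonol (α-iodination of the ketol, loss of HI, enolisation); acetate buffers the HI so that benzyl ethers are kept.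

Step 17
Reactants: 24 2-(3-(benzyloxy)-4-{2-methoxy-4-[3,5,7-tris(benzyloxy)-4-oxo-4H-chromen-2-yl]phenoxy}phenyl)-3,5-dihydroxy-7-methoxy-4H-chromen-4-one
Product: 25 2-(3-hydroxy-4-{2-methoxy-4-[3,5,7-trihydroxy-4-oxo-4H-chromen-2-yl]phenoxy}phenyl)-3,5-dihydroxy-7-methoxy-4H-chromen-4-one (CNP0190193.0)
Conditions: H2 (1 atm), Pd/C (10%), THF/MeOH, rt
Reagents that add atoms: none
Why: Hydrogenolysis of the four benzyl ethers; the chromone double bonds, the methyl ethers and the diaryl ether are not reduced under these mild conditions.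

## Compound list

1 | 4-fluoro-3-hydroxybenzaldehyde | O=Cc1ccc(F)c(O)c1 | starting material
2 | 3-(benzyloxy)-4-fluorobenzaldehyde | O=Cc1ccc(F)c(OCc2ccccc2)c1 | intermediate
3 | methyl (4-hydroxy-3-methoxyphenyl)acetate | COC(=O)Cc1ccc(O)c(OC)c1 | starting material
4 | methyl {4-[2-(benzyloxy)-4-formylphenoxy]-3-methoxyphenyl}acetate | COC(=O)Cc1ccc(Oc2ccc(C=O)cc2OCc2ccccc2)c(OC)c1 | intermediate
5 | methyl {4-[2-(benzyloxy)-4-(1,3-dioxolan-2-yl)phenoxy]-3-methoxyphenyl}acetate | COC(=O)Cc1ccc(Oc2ccc(C3OCCO3)cc2OCc2ccccc2)c(OC)c1 | intermediate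
6 | trimethylsilyl ketene acetal of 5 (E/Z mixture) | COC(O[Si](C)(C)C)=Cc1ccc(Oc2ccc(C3OCCO3)cc2OCc2ccccc2)c(OC)c1 | intermediate (not isolated)
7 | methyl bromo{4-[2-(benzyloxy)-4-(1,3-dioxolan-2-yl)phenoxy]-3-methoxyphenyl}acetate (racemic) | COC(=O)C(Br)c1ccc(Oc2ccc(C3OCCO3)cc2OCc2ccccc2)c(OC)c1 | intermediate
8 | 3,5-bis(benzyloxy)phenol | Oc1cc(OCc2ccccc2)cc(OCc2ccccc2)c1 | starting material
9 | 2,4-bis(benzyloxy)-6-hydroxybenzaldehyde | O=Cc1c(O)cc(OCc2ccccc2)cc1OCc1ccccc1 | intermediate
10 | methyl 2-[3,5-bis(benzyloxy)-2-formylphenoxy]-2-{4-[2-(benzyloxy)-4-(1,3-dioxolan-2-yl)phenoxy]-3-methoxyphenyl}acetate (racemic) | COC(=O)C(Oc1cc(OCc2ccccc2)cc(OCc2ccccc2)c1C=O)c1ccc(Oc2ccc(C3OCCO3)cc2OCc2ccccc2)c(OC)c1 | intermediate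
11 | 2-[3,5-bis(benzyloxy)-2-(hydroxymethyl)phenoxy]-2-{4-[2-(benzyloxy)-4-(1,3-dioxolan-2-yl)phenoxy]-3-methoxyphenyl}ethanol (racemic) | OCC(Oc1cc(OCc2ccccc2)cc(OCc2ccccc2)c1CO)c1ccc(Oc2ccc(C3OCCO3)cc2OCc2ccccc2)c(OC)c1 | intermediate
12 | 2-[3,5-bis(benzyloxy)-2-formylphenoxy]-2-{4-[2-(benzyloxy)-4-(1,3-dioxolan-2-yl)phenoxy]-3-methoxyphenyl}acetaldehyde (racemic) | O=Cc1c(OCc2ccccc2)cc(OCc2ccccc2)cc1OC(C=O)c1ccc(Oc2ccc(C3OCCO3)cc2OCc2ccccc2)c(OC)c1 | intermediate
13 | 5,7-bis(benzyloxy)-2-{4-[2-(benzyloxy)-4-(1,3-dioxolan-2-yl)phenoxy]-3-methoxyphenyl}chromane-3,4-diol (stereoisomer mixture) | OC1c2c(OCc3ccccc3)cc(OCc3ccccc3)cc2OC(c2ccc(Oc3ccc(C4OCCO4)cc3OCc3ccccc3)c(OC)c2)C1O | intermediate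
14 | 5,7-bis(benzyloxy)-2-{4-[2-(benzyloxy)-4-(1,3-dioxolan-2-yl)phenoxy]-3-methoxyphenyl}chromane-3,4-dione (racemic) | O=C1C(=O)c2c(OCc3ccccc3)cc(OCc3ccccc3)cc2OC1c1ccc(Oc2ccc(C3OCCO3)cc2OCc2ccccc2)c(OC)c1 | intermediate (not isolated)
15 | 5,7-bis(benzyloxy)-2-{4-[2-(benzyloxy)-4-(1,3-dioxolan-2-yl)phenoxy]-3-methoxyphenyl}-3-hydroxy-4H-chromen-4-one | O=c1c(O)c(-c2ccc(Oc3ccc(C4OCCO4)cc3OCc3ccccc3)c(OC)c2)oc2cc(OCc3ccccc3)cc(OCc3ccccc3)c12 | intermediate
16 | 3,5,7-tris(benzyloxy)-2-{4-[2-(benzyloxy)-4-(1,3-dioxolan-2-yl)phenoxy]-3-methoxyphenyl}-4H-chromen-4-one | O=c1c(OCc2ccccc2)c(-c2ccc(Oc3ccc(C4OCCO4)cc3OCc3ccccc3)c(OC)c2)oc2cc(OCc3ccccc3)cc(OCc3ccccc3)c12 | intermediate (not isolated)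
17 | 3-(benzyloxy)-4-{2-methoxy-4-[3,5,7-tris(benzyloxy)-4-oxo-4H-chromen-2-yl]phenoxy}benzaldehyde | O=Cc1ccc(Oc2ccc(-c3oc4cc(OCc5ccccc5)cc(OCc5ccccc5)c4c(=O)c3OCc3ccccc3)cc2OC)c(OCc2ccccc2)c1 | intermediate
18 | 1-(2,6-dihydroxy-4-methoxyphenyl)ethanone | CC(=O)c1c(O)cc(OC)cc1O | starting material
19 | 1-[4-methoxy-2,6-bis(methoxymethoxy)phenyl]ethanone | CC(=O)c1c(OCOC)cc(OC)cc1OCOC | intermediate
20 | (E)-3-(3-(benzyloxy)-4-{2-methoxy-4-[3,5,7-tris(benzyloxy)-4-oxo-4H-chromen-2-yl]phenoxy}phenyl)-1-[4-methoxy-2,6-bis(methoxymethoxy)phenyl]prop-2-en-1-one | COCOc1cc(OC)cc(OCOC)c1C(=O)/C=C/c1ccc(Oc2ccc(-c3oc4cc(OCc5ccccc5)cc(OCc5ccccc5)c4c(=O)c3OCc3ccccc3)cc2OC)c(OCc2ccccc2)c1 | intermediate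
21 | trans-[3-(3-(benzyloxy)-4-{2-methoxy-4-[3,5,7-tris(benzyloxy)-4-oxo-4H-chromen-2-yl]phenoxy}phenyl)oxiran-2-yl][4-methoxy-2,6-bis(methoxymethoxy)phenyl]methanone (racemic, one enantiomer drawn) | COCOc1cc(OC)cc(OCOC)c1C(=O)[C@@H]1O[C@H]1c1ccc(Oc2ccc(-c3oc4cc(OCc5ccccc5)cc(OCc5ccccc5)c4c(=O)c3OCc3ccccc3)cc2OC)c(OCc2ccccc2)c1 | intermediate
22 | trans-[3-(3-(benzyloxy)-4-{2-methoxy-4-[3,5,7-tris(benzyloxy)-4-oxo-4H-chromen-2-yl]phenoxy}phenyl)oxiran-2-yl](2,6-dihydroxy-4-methoxyphenyl)methanone (racemic, one enantiomer drawn) | COc1cc(O)c(C(=O)[C@@H]2O[C@H]2c2ccc(Oc3ccc(-c4oc5cc(OCc6ccccc6)cc(OCc6ccccc6)c5c(=O)c4OCc4ccccc4)cc3OC)c(OCc3ccccc3)c2)c(O)c1 | intermediate (not isolated)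
23 | trans-2-(3-(benzyloxy)-4-{2-methoxy-4-[3,5,7-tris(benzyloxy)-4-oxo-4H-chromen-2-yl]phenoxy}phenyl)-3,5-dihydroxy-7-methoxychroman-4-one (racemic, one enantiomer drawn) | COc1cc(-c2oc3cc(OCc4ccccc4)cc(OCc4ccccc4)c3c(=O)c2OCc2ccccc2)ccc1Oc1ccc(cc1OCc1ccccc1)[C@@H]1[C@H](C(=O)c2c(O)cc(OC)cc2O1)O | intermediate
24 | 2-(3-(benzyloxy)-4-{2-methoxy-4-[3,5,7-tris(benzyloxy)-4-oxo-4H-chromen-2-yl]phenoxy}phenyl)-3,5-dihydroxy-7-methoxy-4H-chromen-4-one | COc1cc(-c2oc3cc(OCc4ccccc4)cc(OCc4ccccc4)c3c(=O)c2OCc2ccccc2)ccc1Oc1ccc(cc1OCc1ccccc1)-c1oc2cc(OC)cc(O)c2c(=O)c1O | intermediate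
25 | 2-(3-hydroxy-4-{2-methoxy-4-[3,5,7-trihydroxy-4-oxo-4H-chromen-2-yl]phenoxy}phenyl)-3,5-dihydroxy-7-methoxy-4H-chromen-4-one (CNP0190193.0) | COc1cc(O)c2c(=O)c(O)c(-c3ccc(Oc4ccc(-c5oc6cc(O)cc(O)c6c(=O)c5O)cc4OC)c(O)c3)oc2c1 | target

## Step count and least certain steps

Total step count: 17. Longest linear sequence: 15 steps (1, 2, 3, 4, 6, 7, 8, 9, 10, 11, 13, 14, 15, 16, 17). Steps 5 and 12 are side branches.

**Step 9 (key step).** The most likely failure is electron transfer to the α-aryloxy aldehyde, or a second electron transfer before ring closure, followed by expulsion of the phenoxide and fragmentation. The three alkoxy groups make the aromatic aldehyde harder to reduce than a plain benzaldehyde, so the gap between the two carbonyl groups is narrower than usual. Plain reduction to 11 and intermolecular coupling are lesser risks.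

Fallback: form the same C3–C4 bond as an alkene by metathesis and add the two oxygens afterwards. Set out from 12. Double methylenation with salt-free Ph3P=CH2 (from Ph3PCH3Br and KN(SiMe3)2, THF, −78 to 0 °C) would give the diene 1,5-bis(benzyloxy)-2-ethenyl-3-[1-aryl-prop-2-enyloxy]benzene F1. Ring-closing metathesis with (H2IMes)(PCy3)Cl2Ru=CHPh (second-generation Grubbs catalyst) in CH2Cl2 would give the 2-aryl-5,7-bis(benzyloxy)-2H-chromene F2. Dihydroxylation with OsO4 (cat.) and N-methylmorpholine N-oxide in acetone/water would give the cis-3,4-diol, which is one stereoisomer of 13, where the route is rejoined.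

**Step 2.** The alkoxy group ortho to fluorine slows the displacement, and at the temperature then needed the arylacetate methylene may condense with the aldehyde, or the ester may hydrolyse.

Fallback: make the ether by copper catalysis with the aldehyde already masked. Commercial 4-bromo-3-hydroxybenzaldehyde would be benzylated (BnBr, K2CO3, DMF) to 3-(benzyloxy)-4-bromobenzaldehyde F3. This would be acetalised (ethylene glycol, TsOH, toluene, reflux with removal of water) to 2-[3-(benzyloxy)-4-bromophenyl]-1,3-dioxolane F4. F4 would then be coupled with 3 in an Ullmann ether synthesis (CuI, N,N-dimethylglycine, Cs2CO3, dioxane, 90 °C). The fallback sets out from 3 and returns to the route at 5.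

**Step 10.** The C4 carbinol is benzylic to a phloroglucinol-type ring and ionises easily, so loss of material through cationic oligomerisation is possible. The oxidation could also stop at the ketol stage or cleave the glycol.

Fallback: oxidise stepwise. From 13, MnO2 in CH2Cl2 would oxidise only the benzylic C4 carbinol under neutral conditions to 5,7-bis(benzyloxy)-3-hydroxy-2-aryl-chroman-4-one F5. Alkaline hydrogen peroxide (H2O2, NaOH, MeOH/THF), the dehydrogenating last stage of the classical chalcone-to-flavonol oxidation, would then convert F5 into 15, where the route is rejoined.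

**Step 15.** Ring closure may go to the α-carbon of the epoxide (five-membered closure towards a benzofuranone), methanol may open the epoxide, or the aryl group may shift. The para substituent on this B ring is an aryloxy group, a weaker donor than an alkoxy group.

Fallback: use the one-pot alkaline route (Algar–Flynn–Oyamada reaction), which fails for different reasons than the acid closure. Ketone 18 would be monobenzylated (BnBr, K2CO3, acetone) to 1-[2-(benzyloxy)-6-hydroxy-4-methoxyphenyl]ethanone F6. Condensation of F6 with 17 (KOH, EtOH/THF) would give the 2'-hydroxy-6'-benzyloxy chalcone F7. Alkaline hydrogen peroxide (H2O2, NaOH, MeOH, 0 °C) would then cyclise F7 oxidatively to the 5-O-benzyl flavonol F8. Hydrogenolysis of F8 (H2, Pd/C) removes five benzyl groups and returns to the route at 25. The fallback sets out from 17 and 18.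

## Further compounds

F1 | step 9 | 1,5-bis(benzyloxy)-2-ethenyl-3-(1-{4-[2-(benzyloxy)-4-(1,3-dioxolan-2-yl)phenoxy]-3-methoxyphenyl}prop-2-enyloxy)benzene (racemic) | C=Cc1c(OCc2ccccc2)cc(OCc2ccccc2)cc1OC(C=C)c1ccc(Oc2ccc(C3OCCO3)cc2OCc2ccccc2)c(OC)c1
F2 | step 9 | 5,7-bis(benzyloxy)-2-{4-[2-(benzyloxy)-4-(1,3-dioxolan-2-yl)phenoxy]-3-methoxyphenyl}-2H-chromene (racemic) | C1=Cc2c(OCc3ccccc3)cc(OCc3ccccc3)cc2OC1c1ccc(Oc2ccc(C3OCCO3)cc2OCc2ccccc2)c(OC)c1
F3 | step 2 | 3-(benzyloxy)-4-bromobenzaldehyde | O=Cc1ccc(Br)c(OCc2ccccc2)c1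
F4 | step 2 | 2-[3-(benzyloxy)-4-bromophenyl]-1,3-dioxolane | Brc1ccc(C2OCCO2)cc1OCc1ccccc1
F5 | step 10 | 5,7-bis(benzyloxy)-2-{4-[2-(benzyloxy)-4-(1,3-dioxolan-2-yl)phenoxy]-3-methoxyphenyl}-3-hydroxychroman-4-one (stereoisomer mixture) | O=C1c2c(OCc3ccccc3)cc(OCc3ccccc3)cc2OC(c2ccc(Oc3ccc(C4OCCO4)cc3OCc3ccccc3)c(OC)c2)C1O
F6 | step 15 | 1-[2-(benzyloxy)-6-hydroxy-4-methoxyphenyl]ethanone | CC(=O)c1c(O)cc(OC)cc1OCc1ccccc1
F7 | step 15 | (E)-1-[2-(benzyloxy)-6-hydroxy-4-methoxyphenyl]-3-(3-(benzyloxy)-4-{2-methoxy-4-[3,5,7-tris(benzyloxy)-4-oxo-4H-chromen-2-yl]phenoxy}phenyl)prop-2-en-1-one | COc1cc(O)c(C(=O)/C=C/c2ccc(Oc3ccc(-c4oc5cc(OCc6ccccc6)cc(OCc6ccccc6)c5c(=O)c4OCc4ccccc4)cc3OC)c(OCc3ccccc3)c2)c(OCc2ccccc2)c1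
F8 | step 15 | 5-(benzyloxy)-2-(3-(benzyloxy)-4-{2-methoxy-4-[3,5,7-tris(benzyloxy)-4-oxo-4H-chromen-2-yl]phenoxy}phenyl)-3-hydroxy-7-methoxy-4H-chromen-4-one | COc1cc(-c2oc3cc(OCc4ccccc4)cc(OCc4ccccc4)c3c(=O)c2OCc2ccccc2)ccc1Oc1ccc(cc1OCc1ccccc1)-c1oc2cc(OC)cc(OCc3ccccc3)c2c(=O)c1O
A1 | alternative 1 | 1-[2,4-bis(benzyloxy)-6-(methoxymethoxy)phenyl]-2-diazoethanone | [N-]=[N+]=CC(=O)c1c(OCOC)cc(OCc2ccccc2)cc1OCc1ccccc1
A2 | alternative 1 | benzyl alcohol | OCc1ccccc1
A3 | alternative 1 | methyl 3-(benzyloxy)-4-(4-formyl-2-methoxyphenoxy)benzoate | COC(=O)c1ccc(Oc2ccc(C=O)cc2OC)c(OCc2ccccc2)c1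
A4 | alternative 1 | methyl 3-(benzyloxy)-4-(4-{2-(benzyloxy)-3-[2,4-bis(benzyloxy)-6-(methoxymethoxy)phenyl]-1-hydroxy-3-oxopropyl}-2-methoxyphenoxy)benzoate (diastereomer mixture) | COC(=O)c1ccc(Oc2ccc(C(O)C(OCc3ccccc3)C(=O)c3c(OCOC)cc(OCc4ccccc4)cc3OCc3ccccc3)cc2OC)c(OCc2ccccc2)c1
A5 | alternative 2 | methyl coumalate (methyl 2-oxo-2H-pyran-5-carboxylate) | COC(=O)C1=COC(=O)C=C1
A6 | alternative 2 | 2-{[4-(1,3-dioxolan-2-yl)-2-methoxyphenoxy]ethynyl}-4,4,5,5-tetramethyl-1,3,2-dioxaborolane | COc1cc(C2OCCO2)ccc1OC#CB1OC(C)(C)C(C)(C)O1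
A7 | alternative 2 | methyl 4-[4-(1,3-dioxolan-2-yl)-2-methoxyphenoxy]-3-(4,4,5,5-tetramethyl-1,3,2-dioxaborolan-2-yl)benzoate | COC(=O)c1ccc(Oc2ccc(C3OCCO3)cc2OC)c(B2OC(C)(C)C(C)(C)O2)c1
A8 | alternative 3 | phloroglucinol | Oc1cc(O)cc(O)c1
A9 | alternative 3 | ethyl 2-(benzyloxy)-3-{4-[2-(benzyloxy)-4-(methoxycarbonyl)phenoxy]-3-methoxyphenyl}-3-oxopropanoate (racemic) | CCOC(=O)C(OCc1ccccc1)C(=O)c1ccc(Oc2ccc(C(=O)OC)cc2OCc2ccccc2)c(OC)c1
A10 | alternative 3 | methyl 3-(benzyloxy)-4-{4-[3-(benzyloxy)-5,7-dihydroxy-4-oxo-4H-chromen-2-yl]-2-methoxyphenoxy}benzoate | COC(=O)c1ccc(Oc2ccc(-c3oc4cc(O)cc(O)c4c(=O)c3OCc3ccccc3)cc2OC)c(OCc2ccccc2)c1
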